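**Assumption:** the target is taken as the open hydroxy aldehyde as drawn, trans-(1S,2R). Carbinol 6 and the oxolane building block 7 are used as stereoisomer mixtures, because the key step erases or converges all of their stereocentres.

## Retrosynthetic overview

1. Numbering: 1,2-dihydronaphthalene C1–C8a; ring A = fused arene (C4a–C8a, OMe on C6, OH on C7), ring B = carbocycle C1–C4/C4a/C8a, ring C = 4-hydroxy-3-methoxyphenyl on C1 (primed atoms). Target 15 ⇐ primary silyl ether 14 (O–Si cleavage).
2. Key disconnection: ring B of 14 is cut at C1–C2 and at C4–C4a, giving racemic diarylmethanol 6 and the dialdehyde 10. Forward, one amine/acid catalyst pair joins them in a dehydrative [3+3] annulation that also sets C1 and C2 and places the C3=C4 double bond.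
3. Enabling feature: the two free phenols. The C4' hydroxyl of ring C is para to the C1 attachment, so 6 ionises to a planar para-quinone methide (electrophilic C1, configuration of 6 erased). The C7 hydroxyl of ring A is para to C4a, so C4a is the nucleophilic arene carbon and the C4 carbinol then dehydrates. All stereoisomers of 6 and 10 converge on one product.
4. 6 ⇐ isovanillin 1 + 4-bromo-2-methoxyphenol 3 (aryllithium addition, silyl ethers on and off); 10 ⇐ commercial 2,5-dimethoxyoxolane-3-carbaldehyde 7 (reduction, silylation, acetal hydrolysis).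
5. Ring order: rings A and C are bought; ring B is the only ring made, last, in the key step.

Key step: step 8

## Route

**Step 1**
Reactants: 1 isovanillin (3-hydroxy-4-methoxybenzaldehyde)
Product: 2 3-[(tert-butyldimethylsilyl)oxy]-4-methoxybenzaldehyde
Conditions: TBSCl, imidazole, DMF, rt
Reagents that add atoms: tert-butyldimethylsilyl chloride (TBSCl), CC(C)(C)[Si](C)(C)Cl
Why: Imidazole-mediated silyl ether formation on a phenol, which masks the acidic OH for the organolithium step and leaves the aldehyde untouched.

**Step 2**
Reactants: 3 4-bromo-2-methoxyphenol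
Product: 4 (4-bromo-2-methoxyphenoxy)(tert-butyl)dimethylsilane
Conditions: TBSCl, imidazole, DMF, rt
Reagents that add atoms: tert-butyldimethylsilyl chloride (TBSCl), CC(C)(C)[Si](C)(C)Cl
Why: The same phenol silylation, needed so that bromine–lithium exchange is not quenched by the phenol.

**Step 3**
Reactants: 4 (4-bromo-2-methoxyphenoxy)(tert-butyl)dimethylsilane; 2 3-[(tert-butyldimethylsilyl)oxy]-4-methoxybenzaldehyde
Product: 5 rac-{3-[(tert-butyldimethylsilyl)oxy]-4-methoxyphenyl}{4-[(tert-butyldimethylsilyl)oxy]-3-methoxyphenyl}methanol
Conditions: n-BuLi, THF, −78 °C; then 2, −78 to 0 °C; H2O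
Reagents that add atoms: none
Why: Bromine–lithium exchange followed by 1,2-addition of the aryllithium to the aldehyde should give the diarylmethanol, made racemic on purpose because step 8 erases this centre.

**Step 4**
Reactants: 5 rac-bis-silyl diarylmethanol
Product: 6 rac-(3-hydroxy-4-methoxyphenyl)(4-hydroxy-3-methoxyphenyl)methanol
Conditions: n-Bu4NF, AcOH, THF, 0 °C
Reagents that add atoms: none
Why: Fluoride cleavage of both aryl silyl ethers, buffered with acetic acid so that the freed para-phenol is not held as phenoxide and the carbinol does not ionise.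

**Step 5**
Reactants: 7 2,5-dimethoxyoxolane-3-carbaldehyde (mixture of stereoisomers)
Product: 8 (2,5-dimethoxyoxolan-3-yl)methanol (mixture of stereoisomers)
Conditions: NaBH4, MeOH, 0 °C
Reagents that add atoms: none
Why: Borohydride reduction of the aldehyde to the primary alcohol should leave the two ring acetals untouched, and the isomer mixture is carried on because all its centres are lost later.

**Step 6**
Reactants: 8 (2,5-dimethoxyoxolan-3-yl)methanol
Product: 9 tert-butyl[(2,5-dimethoxyoxolan-3-yl)methoxy]diphenylsilane (mixture of stereoisomers)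
Conditions: TBDPSCl, imidazole, CH2Cl2, rt
Reagents that add atoms: tert-butyldiphenylsilyl chloride (TBDPSCl), CC(C)(C)[Si](Cl)(c1ccccc1)c1ccccc1
Why: Silylation of the primary alcohol with a bulky, acid-stable silyl group that should survive steps 7 and 8.

**Step 7**
Reactants: 9 tert-butyl[(2,5-dimethoxyoxolan-3-yl)methoxy]diphenylsilane
Product: 10 rac-2-{[(tert-butyldiphenylsilyl)oxy]methyl}butanedial
Conditions: 0.5 M aq. HCl, THF, 40 °C; extraction, used crude at once
Reagents that add atoms: water, O
Why: Acid-catalysed hydrolysis of the cyclic bis-acetal is the usual release of a 1,4-dialdehyde from a 2,5-dimethoxyoxolane, and the silyl ether should tolerate dilute acid.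

**Step 8**
Reactants: 6 rac-(3-hydroxy-4-methoxyphenyl)(4-hydroxy-3-methoxyphenyl)methanol; 10 rac-2-{[(tert-butyldiphenylsilyl)oxy]methyl}butanedial
Product: 14 (1S,2R)-3-{[(tert-butyldiphenylsilyl)oxy]methyl}-7-hydroxy-1-(4-hydroxy-3-methoxyphenyl)-6-methoxy-1,2-dihydronaphthalene-2-carbaldehyde, via quinone methide 11 (not isolated), via open-chain adduct 12 (not isolated), via ring-closed carbinol 13 (not isolated)
Conditions: (R)-α,α-diphenyl-2-pyrrolidinemethanol trimethylsilyl ether (20 mol%), (PhO)2P(O)OH (30 mol%), 10 (2 equiv), CHCl3, 0 °C to rt, then 40 °C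
Reagents that add atoms: none
Why: Proposed new method: the acid dehydrates racemic 6 through its ring C para-hydroxyl to the planar quinone methide 11, the enamine formed at the unbranched CH2CHO end of 10 adds 1,6 to the methine carbon of 11 (C1–C2 bond) to give 12, and the branched formyl group of 12 is then attacked by C4a of ring A, para to the free C7 hydroxyl (C4–C4a bond), to give carbinol 13, which loses water through a second, ring A quinone methide to place the C3=C4 double bond; the closest known reaction types are the aminocatalytic α-alkylation of aldehydes with para-quinone methides and other stabilised diarylmethyl cations and the acid-mediated cyclodehydration of 4-arylbutanals to 1,2-dihydronaphthalenes, which have not been merged into one [3+3] annulation of a diarylmethanol. Ring B closes by a 6-exo-trig Friedel–Crafts hydroxyalkylation (arene carbon onto the aldehyde carbon) followed by 1,2-elimination of water. C2 is set by the catalyst, whose diphenyl(silyloxy)methyl group shields one face of the E-enamine so that the (R)-amine should give (2R), and C1 follows by relative topicity in a synclinal open transition state that puts the methine hydrogen of 11 in the crowded sector, the quinoid ring next to the enamine nitrogen and ring A away from the catalyst, which leads to the trans (1S,2R) product. Because both antipodes of 6 pass through achiral 11 and the branched centre of racemic 10 ends as the sp2 carbon C3, all stereoisomers of the two partners should converge on one product. The step needs enamine formation only at the CH2CHO end, which the α-branch next to the other formyl group secures with this bulky amine, and ring closure only onto ring A at C4a, which the free C7 hydroxyl para to C4a secures over the ring C positions that are merely ortho or para to a methoxyl and over C8, which is flanked on both sides. A C1 epimer would end as the cis diastereomer and be removed by chromatography, so the enantiopurity of 14 should rest on the enamine face alone.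

**Step 9**
Reactants: 14 (1S,2R)-3-{[(tert-butyldiphenylsilyl)oxy]methyl}-7-hydroxy-1-(4-hydroxy-3-methoxyphenyl)-6-methoxy-1,2-dihydronaphthalene-2-carbaldehyde
Product: 15 (1S,2R)-7-hydroxy-1-(4-hydroxy-3-methoxyphenyl)-3-(hydroxymethyl)-6-methoxy-1,2-dihydronaphthalene-2-carbaldehyde (target)
Conditions: HF·pyridine, pyridine, THF, 0 °C to rt
Reagents that add atoms: none
Why: Fluoride cleavage of the primary silyl ether under pyridine-buffered, non-basic conditions should leave the epimerisable C2 centre, the β,γ-unsaturated aldehyde and both phenols untouched.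

## Compound list

1 | isovanillin (3-hydroxy-4-methoxybenzaldehyde) | COc1ccc(C=O)cc1O | starting material
2 | 3-[(tert-butyldimethylsilyl)oxy]-4-methoxybenzaldehyde | COc1ccc(C=O)cc1O[Si](C)(C)C(C)(C)C | intermediate
3 | 4-bromo-2-methoxyphenol | COc1cc(Br)ccc1O | starting material
4 | (4-bromo-2-methoxyphenoxy)(tert-butyl)dimethylsilane | COc1cc(Br)ccc1O[Si](C)(C)C(C)(C)C | intermediate
5 | rac-{3-[(tert-butyldimethylsilyl)oxy]-4-methoxyphenyl}{4-[(tert-butyldimethylsilyl)oxy]-3-methoxyphenyl}methanol | COc1ccc(C(O)c2ccc(O[Si](C)(C)C(C)(C)C)c(OC)c2)cc1O[Si](C)(C)C(C)(C)C | intermediate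
6 | rac-(3-hydroxy-4-methoxyphenyl)(4-hydroxy-3-methoxyphenyl)methanol | COc1ccc(C(O)c2ccc(O)c(OC)c2)cc1O | intermediate
7 | 2,5-dimethoxyoxolane-3-carbaldehyde (2,5-dimethoxytetrahydrofuran-3-carbaldehyde), mixture of stereoisomers | COC1CC(C=O)C(OC)O1 | starting material
8 | (2,5-dimethoxyoxolan-3-yl)methanol, mixture of stereoisomers | COC1CC(CO)C(OC)O1 | intermediate
9 | tert-butyl[(2,5-dimethoxyoxolan-3-yl)methoxy]diphenylsilane, mixture of stereoisomers | COC1CC(CO[Si](c2ccccc2)(c2ccccc2)C(C)(C)C)C(OC)O1 | intermediate
10 | rac-2-{[(tert-butyldiphenylsilyl)oxy]methyl}butanedial | O=CCC(CO[Si](c1ccccc1)(c1ccccc1)C(C)(C)C)C=O | intermediate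
11 | 4-[(3-hydroxy-4-methoxyphenyl)methylidene]-2-methoxycyclohexa-2,5-dien-1-one (para-quinone methide, either alkene geometry) | COC1=CC(=Cc2ccc(OC)c(O)c2)C=CC1=O | intermediate (not isolated)
12 | (3R)-2-{[(tert-butyldiphenylsilyl)oxy]methyl}-3-[(R)-(3-hydroxy-4-methoxyphenyl)(4-hydroxy-3-methoxyphenyl)methyl]butanedial, both epimers at C2 | COc1cc([C@@H](c2cc(O)c(OC)cc2)[C@@H](C=O)C(CO[Si](c2ccccc2)(c2ccccc2)C(C)(C)C)C=O)ccc1O | intermediate (not isolated)
13 | (1S,2R)-3-{[(tert-butyldiphenylsilyl)oxy]methyl}-4,7-dihydroxy-1-(4-hydroxy-3-methoxyphenyl)-6-methoxy-1,2,3,4-tetrahydronaphthalene-2-carbaldehyde, epimers at C3 and C4 | COc1cc([C@H]2c3cc(O)c(OC)cc3C(O)C(CO[Si](c3ccccc3)(c3ccccc3)C(C)(C)C)[C@@H]2C=O)ccc1O | intermediate (not isolated)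
14 | (1S,2R)-3-{[(tert-butyldiphenylsilyl)oxy]methyl}-7-hydroxy-1-(4-hydroxy-3-methoxyphenyl)-6-methoxy-1,2-dihydronaphthalene-2-carbaldehyde | COc1cc([C@H]2c3cc(O)c(OC)cc3C=C(CO[Si](c3ccccc3)(c3ccccc3)C(C)(C)C)[C@@H]2C=O)ccc1O | intermediate
15 | (1S,2R)-7-hydroxy-1-(4-hydroxy-3-methoxyphenyl)-3-(hydroxymethyl)-6-methoxy-1,2-dihydronaphthalene-2-carbaldehyde | COc1cc([C@H]2c3cc(O)c(OC)cc3C=C(CO)[C@@H]2C=O)ccc1O | target

## Step count and risks

Total step count: 9. Longest linear sequence: 5 steps (steps 1, 3, 4, 8, 9, or equally steps 5, 6, 7, 8, 9).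

Steps most likely to fail:

1. **Step 8** (labelled step). Self-aldol condensation of the dialdehyde or its acid-driven cyclodehydration to a furan may outrun the conjugate addition. The Friedel–Crafts closure may stall under the buffered acid. The relative topicity at C1 may be poorly controlled, which would divert material into the cis diastereomer. The fallback sets out from 6 and comes back at 14, and splits the event into two known reactions on a partner whose second formyl group is masked. Methyl 3,3-dimethoxypropanoate would be allylated (LiN(i-Pr)2, allyl bromide, THF, −78 °C) to methyl 2-(dimethoxymethyl)pent-4-enoate F1. F1 would be reduced (LiAlH4, Et2O, 0 °C) to 2-(dimethoxymethyl)pent-4-en-1-ol F2, silylated (TBDPSCl, imidazole) to tert-butyl{[2-(dimethoxymethyl)pent-4-en-1-yl]oxy}diphenylsilane F3, and ozonised (O3, CH2Cl2/MeOH, −78 °C; PPh3) to 3-{[(tert-butyldiphenylsilyl)oxy]methyl}-4,4-dimethoxybutanal F4. F4 and 6, under the same amine and acid at 0 °C, should give by the known enamine 1,6-addition to the quinone methide the open-chain aldehyde acetal F5, which would be isolated and freed of its C1 epimer. F5 with CF3CO2H in CH2Cl2 at 0 °C should then undergo the known acetal Friedel–Crafts cyclisation with loss of methanol to give 14.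

2. **Step 7.** The liberated 1,4-dialdehyde may oligomerise by aldol condensation or dehydrate to the furan during hydrolysis and concentration, and the silyl ether may be lost on prolonged acid contact. The fallback sets out from 8 and comes back at 15, and drops the silyl group so that the dialdehyde is stabilised internally. Alcohol 8 would be hydrolysed in water (Amberlyst-15, 60 °C) to 2-(hydroxymethyl)butanedial, which should rest as its cyclic hemiacetal 5-hydroxyoxolane-3-carbaldehyde F6. After filtration, salting out and extraction into ethyl acetate, F6 would be used in place of 10 under the conditions of step 8; the enamine would form at the hemiacetal-masked CH2CHO end after ring opening. This should give the target 15 directly, without steps 6 and 9.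

3. **Step 4.** On loss of the silyl groups the para-phenoxide may expel hydroxide from the carbinol carbon, and the resulting quinone methide would oligomerise. The fallback sets out from 5 and comes back at 6, and frees the phenols at the ketone oxidation level, where no quinone methide can form. Carbinol 5 would be oxidised (MnO2, CH2Cl2, rt) to {3-[(tert-butyldimethylsilyl)oxy]-4-methoxyphenyl}{4-[(tert-butyldimethylsilyl)oxy]-3-methoxyphenyl}methanone F7. F7 would be desilylated (n-Bu4NF, THF, rt) to (3-hydroxy-4-methoxyphenyl)(4-hydroxy-3-methoxyphenyl)methanone F8, and F8 reduced last (NaBH4, EtOH, 0 °C, work-up at pH 7) to 6.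

## Further compounds

F1 | step 8 | methyl 2-(dimethoxymethyl)pent-4-enoate | COC(=O)C(CC=C)C(OC)OC
F2 | step 8 | 2-(dimethoxymethyl)pent-4-en-1-ol | OCC(CC=C)C(OC)OC
F3 | step 8 | tert-butyl{[2-(dimethoxymethyl)pent-4-en-1-yl]oxy}diphenylsilane | C=CCC(CO[Si](c1ccccc1)(c1ccccc1)C(C)(C)C)C(OC)OC
F4 | step 8 | 3-{[(tert-butyldiphenylsilyl)oxy]methyl}-4,4-dimethoxybutanal | O=CCC(CO[Si](c1ccccc1)(c1ccccc1)C(C)(C)C)C(OC)OC
F5 | step 8 | (2R)-3-{[(tert-butyldiphenylsilyl)oxy]methyl}-2-[(R)-(3-hydroxy-4-methoxyphenyl)(4-hydroxy-3-methoxyphenyl)methyl]-4,4-dimethoxybutanal, both epimers at C3 | COc1cc([C@@H](c2cc(O)c(OC)cc2)[C@@H](C=O)C(CO[Si](c2ccccc2)(c2ccccc2)C(C)(C)C)C(OC)OC)ccc1O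
F6 | step 7 | 5-hydroxyoxolane-3-carbaldehyde (cyclic hemiacetal of 2-(hydroxymethyl)butanedial) | O=CC1COC(O)C1
F7 | step 4 | {3-[(tert-butyldimethylsilyl)oxy]-4-methoxyphenyl}{4-[(tert-butyldimethylsilyl)oxy]-3-methoxyphenyl}methanone | COc1ccc(C(=O)c2ccc(O[Si](C)(C)C(C)(C)C)c(OC)c2)cc1O[Si](C)(C)C(C)(C)C
F8 | step 4 | (3-hydroxy-4-methoxyphenyl)(4-hydroxy-3-methoxyphenyl)methanone | COc1ccc(C(=O)c2ccc(O)c(OC)c2)cc1O
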